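**Strategy.** Everything rests on a retro-peroxa-Michael cut of the 1,2-dioxolane (ring O1–O2–C3–C4–C5; C3 bears CH3 and CH2CO2H, C5 bears CH3 and the C15 chain). Because C3 is the β-carbon of the carboxyl group, the O2–C3 bond can be made by conjugate addition of a C5-bound hydroperoxide, as in the presumed biosynthesis. In one operation the key step closes the ring (5-exo-trig) and sets the quaternary centre C3 under catalyst control. Its precursor is an acyclic (S)-configured tertiary hydroperoxide bearing an (E)-β-methyl enoate; C5 is set earlier by catalytic asymmetric oxetane formation and invertive perhydrolysis, and the triene is attached last by cross-metathesis and Suzuki coupling.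

Key step: step 8

Assumption: dec-9-en-2-one is taken as purchasable (otherwise one step from 8-bromooct-1-ene through its Grignard reagent and N-methoxy-N-methylacetamide), and the (R)-binaphthoxide complex of step 1 is assumed to be the antipode that gives the R oxetane (the other antipode is used if the sense is reversed); step 8 is written for the catalyst pseudo-enantiomer that gives the 3R dioxolane.

Step 1
Reactants: 1 dec-9-en-2-one
Product: 3 (R)-2-methyl-2-(oct-7-en-1-yl)oxetane, via oxirane 2 (not isolated)
Conditions: Me3S(O)I, NaH, LaLi3[(R)-binaphthoxide]3 (cat.), (2,4,6-(MeO)3C6H2)3P=O (cat.), MS 5 Å, THF, 25 °C then 45 °C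
Reagents that add atoms: dimethylsulfoxonium methylide (two equivalents; made from trimethylsulfoxonium iodide and NaH), C[S+](C)(=O)[CH2-]
Why: Catalytic asymmetric Corey–Chaykovsky epoxidation of the methyl ketone, in which the chiral lanthanum–lithium binaphthoxide distinguishes methyl from the long alkyl group and sets the quaternary carbon (the later C5) as R, is followed in the same flask by ylide ring expansion of the oxirane (attack at its CH2, then 4-exo-tet closure with loss of DMSO), which does not touch that centre.

Step 2
Reactants: 3 (R)-2-methyl-2-(oct-7-en-1-yl)oxetane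
Product: 4 (S)-3-hydroperoxy-3-methylundec-10-en-1-ol
Conditions: anhydrous H2O2 in Et2O, TMSOTf (cat.), −78 to −40 °C
Reagents that add atoms: hydrogen peroxide, OO
Why: Lewis acid-promoted perhydrolysis of a strained 2,2-disubstituted oxetane: hydrogen peroxide attacks the activated ring at the tertiary carbon from the side opposite to the leaving oxygen (tight ion pair, SN2-like), so the C5–O bond forms with inversion (R oxetane to S hydroperoxide) and the terminal alkene is not affected.

Step 3
Reactants: 4 (S)-3-hydroperoxy-3-methylundec-10-en-1-ol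
Product: 5 (S)-3-methyl-3-[(triethylsilyl)peroxy]undec-10-en-1-ol
Conditions: Et3SiCl (1.05 equiv), Et3N, CH2Cl2, −40 °C
Reagents that add atoms: chlorotriethylsilane, CC[Si](Cl)(CC)CC
Why: Chemoselective silylation: the hydroperoxide is far more acidic than the primary alcohol and should be silylated through its ammonium salt at low temperature without a nucleophilic catalyst, which masks the peroxide as a triethylsilyl peroxide and leaves the alcohol free.

Step 4
Reactants: 5 (S)-3-methyl-3-[(triethylsilyl)peroxy]undec-10-en-1-ol
Product: 6 (S)-3-methyl-3-[(triethylsilyl)peroxy]undec-10-enal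
Conditions: Dess–Martin periodinane, NaHCO3, CH2Cl2, 0 °C
Reagents that add atoms: none
Why: Dess–Martin oxidation of the primary alcohol to the aldehyde under buffered, non-basic conditions that avoid β-elimination of the silylperoxy group.

Step 5
Reactants: 6 (S)-3-methyl-3-[(triethylsilyl)peroxy]undec-10-enal
Product: 7 (S)-4-methyl-4-[(triethylsilyl)peroxy]dodec-11-en-2-one
Conditions: CH2N2, Et2O, 0 to 25 °C
Reagents that add atoms: diazomethane, C=[N+]=[N-]
Why: Diazomethane homologation of an aldehyde to the methyl ketone (hydride shift in the diazonium betaine) installs the future C3 methyl group under neutral conditions that a silyl peroxide tolerates.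

Step 6
Reactants: 7 (S)-4-methyl-4-[(triethylsilyl)peroxy]dodec-11-en-2-one
Product: 8 methyl (2E,5S)-3,5-dimethyl-5-[(triethylsilyl)peroxy]trideca-2,12-dienoate
Conditions: (MeO)2P(O)CH2CO2Me, NaH, THF, 0 to 25 °C; chromatographic removal of the minor Z isomer
Reagents that add atoms: trimethyl phosphonoacetate, COC(=O)CP(=O)(OC)OC
Why: Horner–Wadsworth–Emmons olefination of the methyl ketone should give the trisubstituted enoate with the E isomer favoured (ester trans to the larger C4 substituent); the minor Z isomer is removed because step 8 needs one alkene geometry.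

Step 7
Reactants: 8 methyl (2E,5S)-3,5-dimethyl-5-[(triethylsilyl)peroxy]trideca-2,12-dienoate
Product: 9 methyl (2E,5S)-5-hydroperoxy-3,5-dimethyltrideca-2,12-dienoate
Conditions: HF·pyridine, THF, 0 °C
Reagents that add atoms: none
Why: Fluoride cleavage of the O–Si bond under acidic buffering liberates the tertiary hydroperoxide without base, so conjugate addition does not start before the chiral catalyst is present.

Step 8
Reactants: 9 methyl (2E,5S)-5-hydroperoxy-3,5-dimethyltrideca-2,12-dienoate
Product: 10 methyl 2-[(3R,5S)-3,5-dimethyl-5-(oct-7-en-1-yl)-1,2-dioxolan-3-yl]acetate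
Conditions: quinine- or quinidine-derived bifunctional squaramide (10 mol%, whichever pseudo-enantiomer delivers 10), toluene, −20 °C
Reagents that add atoms: none
Why: Proposed new method: the quinuclidine nitrogen of the catalyst takes the acidic hydroperoxide proton while the squaramide N–H pair binds the ester carbonyl, the terminal peroxide oxygen O2 then adds to the β-carbon C3 of the (E)-enoate and the ester enolate is protonated at the α-carbon (intramolecular peroxa-Michael addition). The closest known reactions are the achiral amine/fluoro-alcohol-mediated conjugate cyclizations of hydroperoxy enoates to 1,2-dioxolanes and 1,2-dioxanes, cinchona-base-catalysed conjugate additions of hydroperoxides to enones, and bifunctional-base-catalysed enantioselective oxa-Michael cyclizations of hydroxy enoates. The 1,2-dioxolane ring (O1–O2–C3–C4–C5) closes in the 5-exo-trig mode. The new quaternary stereocentre C3 is controlled by the catalyst, which selects the π-face of the enoate, because the preset C5 centre (methyl versus primary alkyl) exerts almost no bias of its own. The step needs face selectivity for the 3R configuration (acetate arm trans to the C5 chain) under kinetic control; the single E geometry of the enoate, the two-point binding of hydroperoxide and ester, and a low temperature that suppresses the uncatalysed background reaction and retro-Michael equilibration should secure it.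

Step 9
Reactants: 10 methyl 2-[(3R,5S)-3,5-dimethyl-5-(oct-7-en-1-yl)-1,2-dioxolan-3-yl]acetate
Product: 11 methyl 2-[(3R,5S)-3,5-dimethyl-5-[(7E)-8-(4,4,5,5-tetramethyl-1,3,2-dioxaborolan-2-yl)oct-7-en-1-yl]-1,2-dioxolan-3-yl]acetate
Conditions: vinylboronic acid pinacol ester (3 equiv), second-generation Grubbs catalyst (5 mol%), CH2Cl2, 40 °C
Reagents that add atoms: vinylboronic acid pinacol ester, C=CB1OC(C)(C)C(C)(C)O1
Why: Olefin cross-metathesis of the terminal alkene with the vinyl boronate (loss of ethene) should give the E-alkenyl boronate preferentially, and the hindered dialkyl peroxide without α-hydrogens and the ester should be compatible with the ruthenium carbene.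

Step 10
Reactants: 12 (Z)-hex-3-en-1-ol
Product: 13 (Z)-hex-3-enal
Conditions: Dess–Martin periodinane, NaHCO3, CH2Cl2, 0 °C; used crude
Reagents that add atoms: none
Why: Dess–Martin oxidation under buffered conditions should give the β,γ-unsaturated aldehyde without migration or isomerization of the Z alkene when it is used at once.

Step 11
Reactants: 13 (Z)-hex-3-enal
Product: 14 (1E,4Z)-1-iodohepta-1,4-diene
Conditions: CHI3, CrCl2, THF, 0 °C
Reagents that add atoms: iodoform, IC(I)I
Why: Takai olefination (geminal dichromium species from iodoform and CrCl2) converts the aldehyde into the E vinyl iodide and leaves the Z alkene untouched.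

Step 12
Reactants: 11 methyl 2-[(3R,5S)-3,5-dimethyl-5-[(7E)-8-(4,4,5,5-tetramethyl-1,3,2-dioxaborolan-2-yl)oct-7-en-1-yl]-1,2-dioxolan-3-yl]acetate, 14 (1E,4Z)-1-iodohepta-1,4-diene
Product: 15 methyl 2-[(3R,5S)-3,5-dimethyl-5-[(7E,9E,12Z)-pentadeca-7,9,12-trien-1-yl]-1,2-dioxolan-3-yl]acetate
Conditions: PdCl2(dppf) (5 mol%), K3PO4, THF/H2O, 25 °C
Reagents that add atoms: none
Why: Suzuki–Miyaura coupling of the alkenyl boronate with the alkenyl iodide proceeds with retention at both sp2 carbons and joins C8 and C9 of the side chain to give the 7E,9E,12Z triene; the tetrasubstituted dioxolane lacks α-hydrogens and should survive the mild base.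

Step 13
Reactants: 15 methyl 2-[(3R,5S)-3,5-dimethyl-5-[(7E,9E,12Z)-pentadeca-7,9,12-trien-1-yl]-1,2-dioxolan-3-yl]acetate
Product: 16 2-[(3R,5S)-3,5-dimethyl-5-[(7E,9E,12Z)-pentadeca-7,9,12-trien-1-yl]-1,2-dioxolan-3-yl]acetic acid
Conditions: LiOH, THF/H2O, 0 to 25 °C; then dilute HCl to pH 4
Reagents that add atoms: lithium hydroxide, [Li+].[OH-]
Why: Saponification of the methyl ester with LiOH; both peroxide carbons are quaternary, so no base-induced (Kornblum–DeLaMare type) fragmentation is open, and the low temperature limits retro-Michael ring opening.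

**Compound list**

1 | dec-9-en-2-one | CC(=O)CCCCCCC=C | starting material
2 | (R)-2-methyl-2-(oct-7-en-1-yl)oxirane | C[C@@]1(CCCCCCC=C)CO1 | intermediate
3 | (R)-2-methyl-2-(oct-7-en-1-yl)oxetane | C[C@@]1(CCCCCCC=C)CCO1 | intermediate
4 | (S)-3-hydroperoxy-3-methylundec-10-en-1-ol | C[C@@](OO)(CCO)CCCCCCC=C | intermediate
5 | (S)-3-methyl-3-[(triethylsilyl)peroxy]undec-10-en-1-ol | C[C@@](OO[Si](CC)(CC)CC)(CCO)CCCCCCC=C | intermediate
6 | (S)-3-methyl-3-[(triethylsilyl)peroxy]undec-10-enal | C[C@@](OO[Si](CC)(CC)CC)(CC=O)CCCCCCC=C | intermediate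
7 | (S)-4-methyl-4-[(triethylsilyl)peroxy]dodec-11-en-2-one | C[C@@](OO[Si](CC)(CC)CC)(CC(C)=O)CCCCCCC=C | intermediate
8 | methyl (2E,5S)-3,5-dimethyl-5-[(triethylsilyl)peroxy]trideca-2,12-dienoate | C[C@@](OO[Si](CC)(CC)CC)(C/C(C)=C/C(=O)OC)CCCCCCC=C | intermediate
9 | methyl (2E,5S)-5-hydroperoxy-3,5-dimethyltrideca-2,12-dienoate | C[C@@](OO)(C/C(C)=C/C(=O)OC)CCCCCCC=C | intermediate
10 | methyl 2-[(3R,5S)-3,5-dimethyl-5-(oct-7-en-1-yl)-1,2-dioxolan-3-yl]acetate | C=CCCCCCC[C@@]1(C)C[C@](C)(CC(=O)OC)OO1 | intermediate
11 | methyl 2-[(3R,5S)-3,5-dimethyl-5-[(7E)-8-(4,4,5,5-tetramethyl-1,3,2-dioxaborolan-2-yl)oct-7-en-1-yl]-1,2-dioxolan-3-yl]acetate | CC1(C)OB(/C=C/CCCCCC[C@@]2(C)C[C@](C)(CC(=O)OC)OO2)OC1(C)C | intermediate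
12 | (Z)-hex-3-en-1-ol | CC/C=C\CCO | starting material
13 | (Z)-hex-3-enal | CC/C=C\CC=O | intermediate
14 | (1E,4Z)-1-iodohepta-1,4-diene | CC/C=C\C/C=C/I | intermediate
15 | methyl 2-[(3R,5S)-3,5-dimethyl-5-[(7E,9E,12Z)-pentadeca-7,9,12-trien-1-yl]-1,2-dioxolan-3-yl]acetate | CC/C=C\C/C=C/C=C/CCCCCC[C@@]1(C)C[C@](C)(CC(=O)OC)OO1 | intermediate
16 | 2-[(3R,5S)-3,5-dimethyl-5-[(7E,9E,12Z)-pentadeca-7,9,12-trien-1-yl]-1,2-dioxolan-3-yl]acetic acid | CC/C=C\C/C=C/C=C/CCCCCC[C@@]1(C)C[C@](C)(CC(=O)O)OO1 | target

**Step count.** Total: 13 steps. Longest linear sequence: 11 steps (steps 1 to 9, 12 and 13).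

**Steps most likely to fail**

1. Step 8 (Proposed new method). The catalyst may discriminate the two faces of the enoate poorly, or reversible ring opening may erode the kinetic ratio, so that the C3 epimer forms in a comparable amount. The fallback uses known peroxycarbenium chemistry and sets out from 7. HF·pyridine removes the silyl group and the hydroperoxy ketone closes to the cyclic peroxyhemiketal (5S)-3,5-dimethyl-5-(oct-7-en-1-yl)-1,2-dioxolan-3-ol F1. Acid-catalysed methanolysis (MeOH, TsOH) gives (5S)-3-methoxy-3,5-dimethyl-5-(oct-7-en-1-yl)-1,2-dioxolane F2. Ionization with TiCl4 at −78 °C to the cyclic peroxycarbenium ion and Mukaiyama-type addition of 1-methoxy-1-(trimethylsilyloxy)ethene, which should approach anti to the larger C5 substituent, gives 10, where the route is rejoined; a minor C3 epimer would be separated. In this fallback the O2–C3 bond forms in the hemiketal closure and C3 is set in the C–C bond formation.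

2. Step 6. The phosphonate anion may enolize the hindered β-silylperoxy ketone instead of adding to it. The enolate can then displace at the peroxide oxygen (epoxide formation) or eliminate the peroxide, and the silyl group may be lost. The fallback sets out from 7. Addition of the lithium enolate of methyl acetate (LiN(iPr)2, methyl acetate, THF, −78 °C, short contact) gives methyl (5S)-3-hydroxy-3,5-dimethyl-5-[(triethylsilyl)peroxy]tridec-12-enoate F3. Dehydration with Burgess reagent under neutral conditions gives the conjugated enoate, and after separation of the E isomer the route is rejoined at 8.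

3. Step 5. The diazonium betaine may close to the epoxide or undergo alkyl instead of hydride migration, which lowers the share of methyl ketone. The fallback sets out from 6. Aldehyde-selective, non-basic methyl transfer from MeTi(OiPr)3 (THF, −20 °C) gives (4S)-4-methyl-4-[(triethylsilyl)peroxy]dodec-11-en-2-ol F4 as a mixture of carbinol epimers. Buffered Dess–Martin oxidation converts both epimers into 7, where the route is rejoined.

Further compounds
F1 | step 8 | (5S)-3,5-dimethyl-5-(oct-7-en-1-yl)-1,2-dioxolan-3-ol (both C3 epimers) | C=CCCCCCC[C@@]1(C)CC(C)(O)OO1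
F2 | step 8 | (5S)-3-methoxy-3,5-dimethyl-5-(oct-7-en-1-yl)-1,2-dioxolane (both C3 epimers) | C=CCCCCCC[C@@]1(C)CC(C)(OC)OO1
F3 | step 6 | methyl (5S)-3-hydroxy-3,5-dimethyl-5-[(triethylsilyl)peroxy]tridec-12-enoate (both C3 epimers) | C[C@@](OO[Si](CC)(CC)CC)(CC(C)(O)CC(=O)OC)CCCCCCC=C
F4 | step 5 | (4S)-4-methyl-4-[(triethylsilyl)peroxy]dodec-11-en-2-ol (both C2 epimers) | C[C@@](OO[Si](CC)(CC)CC)(CC(C)O)CCCCCCC=C
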